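Ring B (B1 bridge-bearing carbon, B2 C–OH, B3 C(CH3)2, B4 C–OH, B5 acetyl-bearing carbon, B6 C=O) is disconnected at B1–B2 and B5–B6. A thermal cyclobutenone–ynol ether annulation forges both bonds and the six-membered ring in one operation. The feature exploited is quaternary B3 flanked by oxygenated B2 and B4. Lacking a hydrogen there, the cascade cannot aromatise and stops at a 6,6-dimethylcyclohexa-2,4-dienone, the bis(enol ether) of the ring B triketone. The partners are 3-ethoxy-4,4-dimethylcyclobutenone and a methyl ynol ether whose propargylic CH2 carries the hexasubstituted, dibenzyl-protected ring A. Hydrolysis, C-acetylation at B5 and hydrogenolysis complete the target, which has no stereocentre.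

Key step: step 10

Assumption: ring B is a rapidly tautomerising enolised β-triketone, so every enol form, including the one in the target SMILES, is treated as the same compound.
Abbreviation: Ar = 2,4-bis(benzyloxy)-3-butanoyl-6-methoxy-5-methylphenyl (protected ring A, numbered from the carbon that bears the bridge CH2).

Step 1
Reactants: 1 2,4,6-trihydroxytoluene; 2 butanoyl chloride
Product: 3 1-(2,4,6-trihydroxy-3-methylphenyl)butan-1-one
Conditions: AlCl3 (3.5 equiv), CH2Cl2–MeNO2, 0 → 40 °C; ice/aq HCl
Reagents that add atoms: none
Why: Friedel–Crafts C-acylation of the strongly activated phloroglucinol ring, in which the two free positions of 1 are equivalent and the first acyl group deactivates the ring against a second acylation.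

Step 2
Reactants: 3 1-(2,4,6-trihydroxy-3-methylphenyl)butan-1-one
Product: 4 1-(2,6-dihydroxy-4-methoxy-3-methylphenyl)butan-1-one (aspidinol)
Conditions: Me2SO4 (1.0 equiv), K2CO3 (1.0 equiv), acetone, rt → reflux
Reagents that add atoms: dimethyl sulfate COS(=O)(=O)OC
Why: Williamson-type O-methylation under substrate control, since with one equivalent of base and electrophile the hydroxyl para to the ketone (the most acidic one, and the only one that cannot hydrogen-bond to the carbonyl) should be alkylated ahead of the two ortho hydroxyls.

Step 3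
Reactants: 4 aspidinol
Product: 6 3-butanoyl-2,4-dihydroxy-6-methoxy-5-methylbenzaldehyde, via aryl iminium chloride 5 (not isolated)
Conditions: POCl3 (1.2 equiv), DMF (1.5 equiv), EtOAc, 0 °C → rt; then ice–water
Reagents that add atoms: N,N-dimethylformamide CN(C)C=O; water O
Why: Vilsmeier–Haack formylation at the single free, threefold oxygen-activated ring position, a reaction well established for acylphloroglucinols; the small excess of reagent at low temperature spares the α-carbon of the hydrogen-bonded ketone, and this entry to the bridge carbon avoids a later halomethylation in strong HBr or HCl that benzyl ethers would not tolerate.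

Step 4
Reactants: 6 3-butanoyl-2,4-dihydroxy-6-methoxy-5-methylbenzaldehyde
Product: 7 2,4-bis(benzyloxy)-3-butanoyl-6-methoxy-5-methylbenzaldehyde
Conditions: BnBr (2.6 equiv), K2CO3 (3 equiv), DMF, 60 °C
Reagents that add atoms: benzyl bromide BrCc1ccccc1
Why: Williamson etherification in a dipolar aprotic solvent, which favours O- over C-benzylation of the phenoxides and, with heat and excess reagent, overcomes the chelation of both hydroxyls.

Step 5
Reactants: 7 2,4-bis(benzyloxy)-3-butanoyl-6-methoxy-5-methylbenzaldehyde
Product: 8 1-[2,6-bis(benzyloxy)-3-(hydroxymethyl)-4-methoxy-5-methylphenyl]butan-1-one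
Conditions: NaBH4 (0.5 equiv), THF–MeOH, −10 °C
Reagents that add atoms: none
Why: Chemoselective borohydride reduction, in which the aldehyde reacts fast while the ketone, twisted out of conjugation and shielded by two ortho benzyloxy groups, should stay untouched at low temperature.

Step 6
Reactants: 8 1-[2,6-bis(benzyloxy)-3-(hydroxymethyl)-4-methoxy-5-methylphenyl]butan-1-one
Product: 9 1-[2,6-bis(benzyloxy)-3-(bromomethyl)-4-methoxy-5-methylphenyl]butan-1-one
Conditions: PBr3 (0.4 equiv), Et2O, 0 °C; cold aq NaHCO3 wash, used crude
Reagents that add atoms: phosphorus tribromide BrP(Br)Br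
Why: Standard PBr3 bromination of a benzylic alcohol (bromide displaces the activated phosphite ester), compatible with benzyl ethers and the ketone; the ring is fully substituted, so the reactive bromide cannot alkylate a second ring A and needs no chromatography.

Step 7
Reactants: 10 chloroacetaldehyde dimethyl acetal
Product: 12 methoxyethyne (methoxyacetylene), via sodium methoxyacetylide 11 (not isolated)
Conditions: NaNH2 (3.1 equiv), liq. NH3, −33 °C; NH3 evaporated; cold brine, −20 °C; distilled into THF at −78 °C
Reagents that add atoms: none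
Why: Two successive β-eliminations (methanol, then HCl) followed by deprotonation, the standard preparation of alkoxyacetylenes from chloroacetals; isolating the free alkyne removes the nitrogen bases that would otherwise consume the benzylic bromide in step 8.

Step 8
Reactants: 9 1-[2,6-bis(benzyloxy)-3-(bromomethyl)-4-methoxy-5-methylphenyl]butan-1-one; 12 methoxyethyne
Product: 15 1-[2,6-bis(benzyloxy)-4-methoxy-3-(3-methoxyprop-2-yn-1-yl)-5-methylphenyl]butan-1-one, via lithium methoxyacetylide 13 (not isolated), via bromo(methoxyethynyl)zinc 14 (not isolated)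
Conditions: 12 (1.6 equiv), n-BuLi, THF, −78 °C; ZnBr2, → 0 °C; then 9, PdCl2(DPEphos) (3 mol %), THF, 23 °C; aq NaHCO3 work-up, Et3N-deactivated silica
Reagents that add atoms: none
Why: Negishi sp3–sp coupling of a benzylic bromide with an alkynylzinc halide; unlike the lithium or sodium acetylide, the zinc reagent neither adds to nor enolises the butanoyl ketone, and the basic work-up protects the acid-sensitive ynol ether.

Step 9
Reactants: 16 2-methylpropanoyl chloride (isobutyryl chloride); 17 ethoxyethyne (ethoxyacetylene)
Product: 19 3-ethoxy-4,4-dimethylcyclobut-2-en-1-one, via dimethylketene 18 (not isolated)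
Conditions: Et3N (1.1 equiv), Et2O, 0 °C → reflux; filter, distil
Reagents that add atoms: none
Why: Dehydrochlorination gives dimethylketene, which is trapped in situ by a regioselective ketene–alkyne [2+2] cycloaddition in which the nucleophilic terminal alkyne carbon bonds to the ketene carbonyl carbon, placing OEt next to the C(CH3)2 carbon.

Step 10
Reactants: 15 1-[2,6-bis(benzyloxy)-4-methoxy-3-(3-methoxyprop-2-yn-1-yl)-5-methylphenyl]butan-1-one; 19 3-ethoxy-4,4-dimethylcyclobut-2-en-1-one
Product: 23 2-(ArCH2)-5-ethoxy-3-methoxy-6,6-dimethylcyclohexa-2,4-dien-1-one, via vinylketene 20 (not isolated), via 4-alkenylcyclobutenone 21 (not isolated), via dienylketene 22 (not isolated)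
Conditions: 19 (2.5 equiv), dry degassed toluene, base-washed sealed tube, argon, 120 → 150 °C
Reagents that add atoms: none
Why: Thermal conrotatory four-electron opening of 19 gives vinylketene 20, whose electrophilic ketene carbon is attacked by the nucleophilic, arylmethyl-bearing alkyne carbon of 15 in a [2+2] cycloaddition that makes the B1–B2 and B5–B6 bonds and gives 4-alkenylcyclobutenone 21. Reversible four-electron opening of 21 delivers dienylketene 22, and ring B closes by a disrotatory six-electron electrocyclisation in which the ketene carbon B2 re-bonds to the C(CH3)2 terminus B3. This is the Danheiser cyclobutenone–alkoxyalkyne benzannulation in its interrupted form, because B3 carries no hydrogen, enolisation to a phenol is impossible and the cascade rests at the 2,4-dienone. No stereocentre persists in 23 (the one in 21 is transient), so only regiochemistry must be controlled, and it is fixed by the polarisation of the ynol ether, whose oxygen pushes electron density onto the carbon bearing CH2Ar, matched with that of the ketene. The methyl ynol ether has no β-hydrogen for retro-ene loss of an alkene, an excess of cheap 19 offsets a competing 1,5-hydrogen shift of 20, and heat is used instead of light because the butyrophenone unit would undergo photochemical γ-hydrogen abstraction. The neutral medium should leave the benzyl ethers and the hindered aryl ketone untouched.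

Step 11
Reactants: 23 2-(ArCH2)-5-ethoxy-3-methoxy-6,6-dimethylcyclohexa-2,4-dien-1-one
Product: 24 2-(ArCH2)-3,5-dihydroxy-4,4-dimethylcyclohexa-2,5-dien-1-one (enol form of the trione)
Conditions: 2 M aq HCl, THF, 50 °C, argon
Reagents that add atoms: water O
Why: Acid-catalysed hydrolysis of two vinylogous esters by conjugate addition of water and loss of alcohol; both enol ethers converge on the same enolised trione, and the aryl benzyl ethers, the aryl methyl ether and the ketone are stable to dilute acid.

Step 12
Reactants: 24 2-(ArCH2)-3,5-dihydroxy-4,4-dimethylcyclohexa-2,5-dien-1-one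
Product: 25 2-acetyl-6-(ArCH2)-3,5-dihydroxy-4,4-dimethylcyclohexa-2,5-dien-1-one
Conditions: Ac2O (1.3 equiv), Et3N (2.2 equiv), DMAP (0.2 equiv), CH2Cl2, 0 °C → rt; dilute aq HCl work-up
Reagents that add atoms: acetic anhydride CC(=O)OC(C)=O
Why: DMAP-catalysed C-acylation of a cyclic 1,3-dione, in which kinetic enol acetates re-enter the acylpyridinium/enolate equilibrium and funnel to the C-acetyl β-triketone at B5 (the only ring B carbon still bearing hydrogen), which is held as its stabilised enolate, while the benzyl ethers keep ring A from being acetylated.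

Step 13
Reactants: 25 2-acetyl-6-(ArCH2)-3,5-dihydroxy-4,4-dimethylcyclohexa-2,5-dien-1-one
Product: 26 2-acetyl-6-[(3-butanoyl-2,4-dihydroxy-6-methoxy-5-methylphenyl)methyl]-3,5-dihydroxy-4,4-dimethylcyclohexa-2,5-dien-1-one (target)
Conditions: H2 (1 atm), 10% Pd/C, EtOAc, rt; filtration through Celite
Reagents that add atoms: none
Why: Catalytic hydrogenolysis of two aryl benzyl ethers; the chelated enol-triketone, the diarylmethane-type C–C bonds and the aryl ketone are inert at one atmosphere, and the neutral medium avoids acid- or base-induced scrambling of the methylene bridge.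

Compound list
1 | 2,4,6-trihydroxytoluene | Cc1c(O)cc(O)cc1O | starting material
2 | butanoyl chloride | CCCC(=O)Cl | starting material
3 | 1-(2,4,6-trihydroxy-3-methylphenyl)butan-1-one | CCCC(=O)c1c(O)cc(O)c(C)c1O | intermediate
4 | 1-(2,6-dihydroxy-4-methoxy-3-methylphenyl)butan-1-one (aspidinol) | CCCC(=O)c1c(O)cc(OC)c(C)c1O | intermediate
5 | (3-butanoyl-2,4-dihydroxy-6-methoxy-5-methylphenyl)methylidene(dimethyl)ammonium chloride | CCCC(=O)c1c(O)c(C)c(OC)c(C=[N+](C)C)c1O.[Cl-] | intermediate
6 | 3-butanoyl-2,4-dihydroxy-6-methoxy-5-methylbenzaldehyde | CCCC(=O)c1c(O)c(C)c(OC)c(C=O)c1O | intermediate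
7 | 2,4-bis(benzyloxy)-3-butanoyl-6-methoxy-5-methylbenzaldehyde | CCCC(=O)c1c(OCc2ccccc2)c(C)c(OC)c(C=O)c1OCc3ccccc3 | intermediate
8 | 1-[2,6-bis(benzyloxy)-3-(hydroxymethyl)-4-methoxy-5-methylphenyl]butan-1-one | CCCC(=O)c1c(OCc2ccccc2)c(C)c(OC)c(CO)c1OCc3ccccc3 | intermediate
9 | 1-[2,6-bis(benzyloxy)-3-(bromomethyl)-4-methoxy-5-methylphenyl]butan-1-one | CCCC(=O)c1c(OCc2ccccc2)c(C)c(OC)c(CBr)c1OCc3ccccc3 | intermediate
10 | chloroacetaldehyde dimethyl acetal | COC(CCl)OC | starting material
11 | sodium methoxyacetylide | COC#C[Na] | intermediate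
12 | methoxyethyne | COC#C | intermediate
13 | lithium methoxyacetylide | COC#C[Li] | intermediate
14 | bromo(methoxyethynyl)zinc | COC#C[Zn]Br | intermediate
15 | 1-[2,6-bis(benzyloxy)-4-methoxy-3-(3-methoxyprop-2-yn-1-yl)-5-methylphenyl]butan-1-one | CCCC(=O)c1c(OCc2ccccc2)c(C)c(OC)c(CC#COC)c1OCc3ccccc3 | intermediate
16 | 2-methylpropanoyl chloride | CC(C)C(=O)Cl | starting material
17 | ethoxyethyne | CCOC#C | starting material
18 | dimethylketene | CC(C)=C=O | intermediate
19 | 3-ethoxy-4,4-dimethylcyclobut-2-en-1-one | CCOC1=CC(=O)C1(C)C | intermediate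
20 | 3-ethoxy-4-methylpenta-1,3-dien-1-one (vinylketene) | CCOC(C=C=O)=C(C)C | intermediate
21 | 2-(ArCH2)-4-(1-ethoxy-2-methylprop-1-enyl)-3-methoxycyclobut-2-en-1-one (racemic, transient) | CCCC(=O)c1c(OCc2ccccc2)c(C)c(OC)c(CC3=C(OC)C(C(OCC)=C(C)C)C3=O)c1OCc4ccccc4 | intermediate
22 | (3E)-2-(ArCH2)-5-ethoxy-3-methoxy-6-methylhepta-1,3,5-trien-1-one (dienylketene, chain carbons cis across C3=C4) | CCCC(=O)c1c(OCc2ccccc2)c(C)c(OC)c(CC(=C=O)/C(OC)=C\C(OCC)=C(C)C)c1OCc3ccccc3 | intermediate
23 | 2-(ArCH2)-5-ethoxy-3-methoxy-6,6-dimethylcyclohexa-2,4-dien-1-one | CCCC(=O)c1c(OCc2ccccc2)c(C)c(OC)c(CC3=C(OC)C=C(OCC)C(C)(C)C3=O)c1OCc4ccccc4 | intermediate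
24 | 2-(ArCH2)-3,5-dihydroxy-4,4-dimethylcyclohexa-2,5-dien-1-one | CCCC(=O)c1c(OCc2ccccc2)c(C)c(OC)c(CC3=C(O)C(C)(C)C(O)=CC3=O)c1OCc4ccccc4 | intermediate
25 | 2-acetyl-6-(ArCH2)-3,5-dihydroxy-4,4-dimethylcyclohexa-2,5-dien-1-one | CCCC(=O)c1c(OCc2ccccc2)c(C)c(OC)c(CC3=C(O)C(C)(C)C(O)=C(C(C)=O)C3=O)c1OCc4ccccc4 | intermediate
26 | 2-acetyl-6-[(3-butanoyl-2,4-dihydroxy-6-methoxy-5-methylphenyl)methyl]-3,5-dihydroxy-4,4-dimethylcyclohexa-2,5-dien-1-one | CCCC(=O)c1c(O)c(C)c(OC)c(CC2=C(O)C(C)(C)C(O)=C(C(C)=O)C2=O)c1O | target

Total step count: 13. Longest linear sequence: 11 (steps 1–6, 8, 10–13).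

Steps most likely to fail

1. Step 10. The donor-stabilised cyclobutenone may open only sluggishly, since one methyl group must rotate inward. The vinylketene may also be drained by a 1,5-hydrogen shift, or the ynol ether may degrade thermally before it is captured. The fallback sets out from bromide 9 and returns at 25, bypassing steps 8 and 10–12. Commercial 2,4,6-trihydroxyacetophenone is dearomatised by geminal C-methylation (MeI, NaOMe, MeOH) to 2-acetyl-3,5-dihydroxy-4,4-dimethylcyclohexa-2,5-dien-1-one F1. The dianion of F1 (NaH, 2.1 equiv, THF–DMF, 0 °C → rt) is then C-benzylated by 9 at its free, more basic ring carbon. This gives 25, which enters step 13 unchanged.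

2. Step 8. Zinc salts may ionise the electron-rich benzylic bromide or promote hydration of the ynol ether during work-up, and homocoupling of either partner may compete with cross-coupling. The fallback sets out from 13 and 9 and returns at 15. Lithium acetylide 13 is quenched with Bu3SnCl to give distillable tributyl(methoxyethynyl)stannane F2. This is joined to 9 by a Stille coupling (Pd2(dba)3, tri(2-furyl)phosphine, THF, 50 °C). The neutral conditions are free of Lewis acid and base, and a KF wash precedes deactivated silica.

3. Step 2. Over-methylation and competing alkylation of a chelated hydroxyl may erode the selectivity among three phenols. The fallback sets out from 3 and returns at 4. It replaces kinetic selection by chelation-directed deprotection. Exhaustive methylation (excess Me2SO4, K2CO3, acetone, reflux) gives 1-(2,4,6-trimethoxy-3-methylphenyl)butan-1-one F3. Excess BCl3 (CH2Cl2, 0 °C → rt) then removes only the two methoxy groups that flank and chelate through the ketone. The para methoxy group, which lacks this assistance, remains, and the product is 4.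

Further compounds
F1 | step 10 | 2-acetyl-3,5-dihydroxy-4,4-dimethylcyclohexa-2,5-dien-1-one (acetylfilicinic acid) | CC(=O)C1=C(O)C(C)(C)C(O)=CC1=O
F2 | step 8 | tributyl(methoxyethynyl)stannane | CCCC[Sn](CCCC)(CCCC)C#COC
F3 | step 2 | 1-(2,4,6-trimethoxy-3-methylphenyl)butan-1-one | CCCC(=O)c1c(OC)cc(OC)c(C)c1OC
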